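**Strategy.** Everything rests on cutting the acyl–vinyl bond C11–C12 of the α-methylene-γ-butyrolactone (ring O–C6–C7–C11(=C13)–C12; germacranolide locants), which is trans-fused to the ten-membered carbocycle. The precursor is an acyclic homopropargylic alcohol (C6–OH syn to C7–C≡CH) whose stereocentres C6–C9 are C2–C5 of a 3-C-ethynyl-D-altrose made from methyl α-D-glucopyranoside. In one operation a palladium-catalysed cyclocarbonylation takes up CO on the hydroxyl and closes the lactone by syn insertion of the alkyne into the Pd–acyl bond, forming C11–C12 and the exocyclic methylene. A silicon-tethered ring-closing metathesis (C1=C10), a chloroallylborane-derived cis-vinyl epoxide and a final macrocyclic metathesis (C4=C5) complete the ring.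

Key step: step 9

Remarks on the chemistry
- Locants C1–C14 are germacranolide locants: C11 is the lactone α-carbon, C12 the lactone carbonyl, C13 the exocyclic methylene, C14 the ester carbon on C10. Sugar carbons C1–C6 become C5–C10.
- Assumption: the two reagent-controlled steps follow the usual sense of induction. The borane made from (−)-Ipc2BOMe attacks the Si face of acrolein (step 11), and D-(−)-diethyl tartrate gives the (2R,3S)-epoxy alcohol from (Z)-2-methylbut-2-en-1-ol (step 17).
- Compounds 20–24 and 30 are named with target locants; all their stereocentres except C3 of 20 and 21 have the spatial arrangement of the target.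

Step 1
Reactants: 1 methyl α-D-glucopyranoside; 2 2-(dimethoxymethyl)naphthalene
Product: 3 methyl 4,6-O-[(R)-naphthalen-2-ylmethylidene]-α-D-glucopyranoside
Conditions: camphorsulfonic acid (cat.), DMF, 60 °C, 200 mbar
Reagents that add atoms: 2-(dimethoxymethyl)naphthalene 2, COC(OC)c1ccc2ccccc2c1
Why: Acid-catalysed transacetalisation gives the thermodynamic 4,6-O-arylidene acetal (aryl equatorial), which locks the 4C1 chair for step 3 and later leaves an oxidatively removable naphthylmethyl ether on O4.

Step 2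
Reactants: 3 methyl 4,6-O-[(R)-naphthalen-2-ylmethylidene]-α-D-glucopyranoside
Product: 5 methyl 2,3-anhydro-4,6-O-[(R)-naphthalen-2-ylmethylidene]-α-D-mannopyranoside, via 2-O-tosylate 4 (not isolated)
Conditions: NaH (2.5 equiv), N-tosylimidazole (1.1 equiv), DMF, 0 °C to rt
Reagents that add atoms: none
Why: The more acidic 2-OH next to the axial anomeric methoxy group is sulfonylated selectively and the 3-alkoxide displaces it (intramolecular Williamson epoxide closure with inversion at C2), giving the manno epoxide.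

Step 3
Reactants: 5 methyl 2,3-anhydro-4,6-O-[(R)-naphthalen-2-ylmethylidene]-α-D-mannopyranoside; 6 (trimethylsilyl)acetylene
Product: 7 methyl 3-deoxy-4,6-O-[(R)-naphthalen-2-ylmethylidene]-3-C-[(trimethylsilyl)ethynyl]-α-D-altropyranoside
Conditions: 6, nBuLi, toluene, 0 °C; Et2AlCl; then 5, toluene, 0 to 50 °C
Reagents that add atoms: (trimethylsilyl)acetylene 6, C#C[Si](C)(C)C
Why: The alkynylalane opens the conformationally locked epoxide trans-diaxially at C3 with inversion (Fürst–Plattner rule), which sets the ethynyl-bearing centre (later C7) trans to the free 2-OH (later O6) and cis to O4 (later O8).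

Step 4
Reactants: 7 methyl 3-deoxy-4,6-O-[(R)-naphthalen-2-ylmethylidene]-3-C-[(trimethylsilyl)ethynyl]-α-D-altropyranoside
Product: 8 methyl 3-deoxy-4-O-(naphthalen-2-ylmethyl)-3-C-[(trimethylsilyl)ethynyl]-α-D-altropyranoside
Conditions: Et3SiH, PhBCl2, 4 Å molecular sieves, CH2Cl2, −78 °C
Reagents that add atoms: none
Why: Regioselective reductive opening of the 4,6-O-arylidene acetal: the boron Lewis acid binds the less hindered O6 and hydride adds to the oxocarbenium ion, leaving the arylmethyl ether on O4 and a free primary 6-OH.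

Step 5
Reactants: 8 methyl 3-deoxy-4-O-(naphthalen-2-ylmethyl)-3-C-[(trimethylsilyl)ethynyl]-α-D-altropyranoside
Product: 9 methyl 3-deoxy-4-O-(naphthalen-2-ylmethyl)-3-C-[(trimethylsilyl)ethynyl]-α-D-altro-hexodialdo-1,5-pyranoside
Conditions: TEMPO (0.2 equiv), PhI(OAc)2 (1.2 equiv), CH2Cl2, rt
Reagents that add atoms: none
Why: Oxoammonium oxidation is selective for the primary 6-OH over the hindered axial secondary 2-OH and stops at the aldehyde.

Step 6
Reactants: 9 methyl 3-deoxy-4-O-(naphthalen-2-ylmethyl)-3-C-[(trimethylsilyl)ethynyl]-α-D-altro-hexodialdo-1,5-pyranoside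
Product: 11 methyl 3,6,7-trideoxy-3-C-ethynyl-4-O-(naphthalen-2-ylmethyl)-α-D-altro-hept-6-ynopyranoside, via C-silyl diyne 10 (not isolated)
Conditions: dimethyl (1-diazo-2-oxopropyl)phosphonate (1.5 equiv), K2CO3 (3 equiv), MeOH, 0 °C to rt
Reagents that add atoms: dimethyl (1-diazo-2-oxopropyl)phosphonate, CC(=O)C(=[N+]=[N-])P(=O)(OC)OC
Why: Seyferth–Gilbert homologation with the Ohira–Bestmann reagent turns the aldehyde into the terminal alkyne (the equatorial formyl group is the stable epimer, so C5 is kept), and the methanolic carbonate also removes the C-silyl group.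

Step 7
Reactants: 11 methyl 3,6,7-trideoxy-3-C-ethynyl-4-O-(naphthalen-2-ylmethyl)-α-D-altro-hept-6-ynopyranoside
Product: 12 3,6,7-trideoxy-3-C-ethynyl-4-O-(naphthalen-2-ylmethyl)-D-altro-hept-6-ynopyranose (anomeric mixture)
Conditions: 2 M HCl, 1,4-dioxane, 70 °C
Reagents that add atoms: water, O
Why: Acid hydrolysis of the methyl glycoside (a 3-deoxy glycoside, cleaved under conditions that spare the arylmethyl ether and both alkynes) frees the hemiacetal, the masked C5 aldehyde.

Step 8
Reactants: 12 3,6,7-trideoxy-3-C-ethynyl-4-O-(naphthalen-2-ylmethyl)-D-altro-hept-6-ynopyranose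
Product: 13 (3R,4S,5S,6R)-4-ethynyl-5-(naphthalen-2-ylmethoxy)oct-1-en-7-yne-3,6-diol
Conditions: Ph3PCH3Br (5 equiv), KOtBu (4.8 equiv), THF, 0 °C to rt
Reagents that add atoms: methyltriphenylphosphonium bromide, C[P+](c1ccccc1)(c1ccccc1)c1ccccc1.[Br-]
Why: Wittig methylenation of the open-chain aldehyde in equilibrium with the lactol opens the pyranose, turns sugar C1 into the C5=C4 vinyl group and frees the ring oxygen as the C9 hydroxyl; the α-alkoxide prevents epimerisation.

Step 9
Reactants: 13 (3R,4S,5S,6R)-4-ethynyl-5-(naphthalen-2-ylmethoxy)oct-1-en-7-yne-3,6-diol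
Product: 14 (4S,5R)-5-ethenyl-4-[(1S,2R)-2-hydroxy-1-(naphthalen-2-ylmethoxy)but-3-yn-1-yl]-3-methylideneoxolan-2-one
Conditions: PdCl2 (5 mol%), SnCl2 (5 mol%), PPh3 (10 mol%), CO (8 bar), MeCN, 75 °C
Reagents that add atoms: carbon monoxide, [C-]#[O+]
Why: Divalent palladium, the C6 hydroxyl and CO give an alkoxycarbonylpalladium species; the C7 ethynyl group then inserts syn into its Pd–C(=O)O bond, which forms C11–C12 and closes the lactone, and protonolysis of the vinyl–palladium bond by the HCl released leaves the exocyclic methylene and returns the catalyst without a change of oxidation state. The closest known reaction type is the palladium-catalysed cyclocarbonylation of homopropargylic alcohols to α-methylene-γ-butyrolactones. The only ring closed is the five-membered lactone, by 5-exo-dig insertion. No stereocentre is created; the trans fusion follows from the C6/C7 configuration taken from the altrose. The step must choose the C6 over the C9 hydroxyl and the C7 ethynyl over the C9 ethynyl group: only the O6/C11 pair can close a five-membered ring (O9 would need a six-membered insertion at C11 or a four-membered one at C10), and O8 is blocked as the naphthylmethyl ether.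

Step 10
Reactants: 14 (4S,5R)-5-ethenyl-4-[(1S,2R)-2-hydroxy-1-(naphthalen-2-ylmethoxy)but-3-yn-1-yl]-3-methylideneoxolan-2-one
Product: 15 methyl (3R,4S)-4-[(2R,3S)-2-ethenyl-4-methylidene-5-oxooxolan-3-yl]-3-hydroxy-2-methylidene-4-(naphthalen-2-ylmethoxy)butanoate
Conditions: Pd(OAc)2 (1 mol%), 2-(diphenylphosphino)pyridine (20 mol%), CH3SO3H (20 mol%), CO (30 bar), MeOH, 50 °C
Reagents that add atoms: carbon monoxide, [C-]#[O+]; methanol, CO
Why: Markovnikov methoxycarbonylation of the remaining terminal alkyne (palladium/2-pyridylphosphine/acid hydroesterification) puts CO2Me on the internal carbon C10 and gives the 2-substituted acrylate; the alkenes and the lactone are inert to this alkyne-selective catalyst.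

Step 11
Reactants: 16 acrolein; 17 allyl chloride
Product: 18 (3R,4R)-4-chlorohexa-1,5-dien-3-ol
Conditions: 17, LiN(c-C6H11)2, (−)-Ipc2BOMe, BF3·OEt2, THF/Et2O, −95 °C; then 16, −95 °C; ethanolamine work-up
Reagents that add atoms: allyl chloride 17, ClCC=C
Why: Brown-type allylboration with the (Z)-γ-chloroallyl diisopinocampheylborane runs through a chair transition state, so the Z geometry gives the syn chlorohydrin and the isopinocampheyl groups fix the absolute configuration; the product stores C2 and C3 of the target.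

Step 12
Reactants: 15 methyl (3R,4S)-4-[(2R,3S)-2-ethenyl-4-methylidene-5-oxooxolan-3-yl]-3-hydroxy-2-methylidene-4-(naphthalen-2-ylmethoxy)butanoate; 18 (3R,4R)-4-chlorohexa-1,5-dien-3-ol
Product: 20 mixed diisopropylsilylene acetal joining O9 of 15 to the hydroxyl oxygen (O2) of 18, via chlorosilane 19 (not isolated)
Conditions: 18, iPr2SiCl2 (3 equiv), imidazole, CH2Cl2, 0 °C, excess silane evaporated; then 15, imidazole, DMAP, DMF, rt
Reagents that add atoms: dichlorodi(propan-2-yl)silane, CC(C)[Si](Cl)(Cl)C(C)C; chlorohydrin 18, C=C[C@@H](O)[C@H](Cl)C=C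
Why: Stepwise silylation with a dialkyldichlorosilane gives the unsymmetrical silaketal, because the C9 hydroxyl is the only free hydroxyl of 15 and displaces chloride from monochlorosilane 19.

Step 13
Reactants: 20 mixed diisopropylsilylene acetal of 15 and 18
Product: 21 2,2-diisopropyl-1,3-dioxa-2-silacyclohept-5-ene (ring Si–O9–C9–C10=C1–C2–O2) with CO2Me on C10, the (R)-1-chloroprop-2-enyl group on C2 and the lactone side chain on C9
Conditions: second-generation Grubbs catalyst (10 mol%), CH2Cl2 (5 mM), 40 °C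
Reagents that add atoms: none
Why: Temporary silicon-tethered ring-closing metathesis: the carbene formed at the C1 vinyl group should close the seven-membered ring onto the acrylate faster than any larger ring, and the small ring forces C9 and C2 cis on the new trisubstituted C1=C10 bond.

Step 14
Reactants: 21 seven-membered silaketal
Product: 23 9-O-acetyl (E)-enoate carrying the (2R,3S)-3-ethenyloxiran-2-yl group on C1 and the naphthylmethyl ether on O8, via epoxy alcohol 22 (not isolated)
Conditions: Bu4NF (2.5 equiv), THF, 0 °C; then Ac2O, pyridine, DMAP, 0 °C to rt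
Reagents that add atoms: acetic anhydride, CC(=O)OC(C)=O
Why: Fluoride cleaves both Si–O bonds, the freed C2 alkoxide displaces the anti-periplanar allylic chloride at C3 with inversion (syn chlorohydrin to cis epoxide), and the remaining C9 hydroxyl is acetylated in the same flask.

Step 15
Reactants: 23 9-O-acetyl epoxy enoate with O8 naphthylmethyl ether
Product: 24 9-O-acetyl 8-hydroxy epoxy enoate
Conditions: DDQ (1.5 equiv), CH2Cl2/pH 7 phosphate buffer (10:1), 0 °C to rt
Reagents that add atoms: none
Why: DDQ cleaves the electron-rich 2-naphthylmethyl ether oxidatively under buffered conditions that leave the vinyl epoxide, the acetate and the enoates untouched.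

Step 16
Reactants: 25 angelic acid ((Z)-2-methylbut-2-enoic acid)
Product: 26 (Z)-2-methylbut-2-en-1-ol
Conditions: LiAlH4, Et2O, 0 °C
Reagents that add atoms: none
Why: Hydride reduction of the acid gives the allylic alcohol with the Z double bond retained.

Step 17
Reactants: 26 (Z)-2-methylbut-2-en-1-ol
Product: 27 [(2R,3S)-2,3-dimethyloxiran-2-yl]methanol
Conditions: Ti(OiPr)4 (10 mol%), D-(−)-diethyl tartrate (12 mol%), tBuOOH, 4 Å molecular sieves, CH2Cl2, −20 °C
Reagents that add atoms: tert-butyl hydroperoxide, CC(C)(C)OO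
Why: Sharpless asymmetric epoxidation: the titanium tartrate complex delivers oxygen to one face of the allylic alcohol and sets both epoxide centres, cis because the olefin is Z.

Step 18
Reactants: 27 [(2R,3S)-2,3-dimethyloxiran-2-yl]methanol
Product: 28 (2S,3S)-2,3-dimethyloxirane-2-carboxylic acid
Conditions: RuCl3·xH2O (2 mol%), NaIO4 (4 equiv), CCl4/MeCN/H2O, rt
Reagents that add atoms: sodium periodate, [Na+].[O-]I(=O)(=O)=O; water, O
Why: RuO4 generated in situ oxidises the primary alcohol to the acid without opening the epoxide; the descriptor at C2 changes only because the substituent priorities change.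

Step 19
Reactants: 24 9-O-acetyl 8-hydroxy epoxy enoate; 28 (2S,3S)-2,3-dimethyloxirane-2-carboxylic acid
Product: 30 8-O-[(2S,3S)-2,3-dimethyloxirane-2-carbonyl] 9-O-acetyl epoxy enoate (open-chain diene with vinyl groups on C6 and C3), via mixed anhydride 29 (not isolated)
Conditions: 28, 2,4,6-trichlorobenzoyl chloride, Et3N, toluene, rt; then 24, DMAP, toluene, rt
Reagents that add atoms: acid 28, OC(=O)[C@@]1(C)O[C@H]1C
Why: Yamaguchi esterification through mixed anhydride 29 acylates the hindered C8 hydroxyl under mild conditions that spare both epoxides and should keep the acetate on O9.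

Step 20
Reactants: 30 open-chain diene
Product: 31 target CNP0077533.1
Conditions: second-generation Hoveyda–Grubbs catalyst (15 mol%), CH2Cl2 (1 mM), 40 °C
Reagents that add atoms: none
Why: Ring-closing metathesis of the two monosubstituted vinyl groups closes the ten-membered ring; the cis C1=C10 bond, the cis epoxide and the trans lactone should leave only the Z geometry at C4=C5 within reach, the two electron-poor 1,1-disubstituted olefins should not compete, and 40 °C stays below the range where the dialkenyl epoxide could undergo a Cope rearrangement.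

**Compound list**

1 | methyl α-D-glucopyranoside | CO[C@H]1O[C@H](CO)[C@@H](O)[C@H](O)[C@H]1O | starting material
2 | 2-(dimethoxymethyl)naphthalene | COC(OC)c1ccc2ccccc2c1 | starting material
3 | methyl 4,6-O-[(R)-naphthalen-2-ylmethylidene]-α-D-glucopyranoside | CO[C@H]1O[C@@H]2CO[C@@H](c3ccc4ccccc4c3)O[C@H]2[C@H](O)[C@H]1O | intermediate
4 | methyl 2-O-(4-methylbenzenesulfonyl)-4,6-O-[(R)-naphthalen-2-ylmethylidene]-α-D-glucopyranoside | CO[C@H]1O[C@@H]2CO[C@@H](c3ccc4ccccc4c3)O[C@H]2[C@H](O)[C@H]1OS(=O)(=O)c1ccc(C)cc1 | intermediate (not isolated)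
5 | methyl 2,3-anhydro-4,6-O-[(R)-naphthalen-2-ylmethylidene]-α-D-mannopyranoside | CO[C@H]1O[C@@H]2CO[C@@H](c3ccc4ccccc4c3)O[C@H]2[C@@H]5O[C@H]15 | intermediate
6 | (trimethylsilyl)acetylene | C#C[Si](C)(C)C | starting material
7 | methyl 3-deoxy-4,6-O-[(R)-naphthalen-2-ylmethylidene]-3-C-[(trimethylsilyl)ethynyl]-α-D-altropyranoside | CO[C@H]1O[C@@H]2CO[C@@H](c3ccc4ccccc4c3)O[C@H]2[C@@H](C#C[Si](C)(C)C)[C@@H]1O | intermediate
8 | methyl 3-deoxy-4-O-(naphthalen-2-ylmethyl)-3-C-[(trimethylsilyl)ethynyl]-α-D-altropyranoside | CO[C@H]1O[C@H](CO)[C@@H](OCc2ccc3ccccc3c2)[C@@H](C#C[Si](C)(C)C)[C@@H]1O | intermediate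
9 | methyl 3-deoxy-4-O-(naphthalen-2-ylmethyl)-3-C-[(trimethylsilyl)ethynyl]-α-D-altro-hexodialdo-1,5-pyranoside | CO[C@H]1O[C@H](C=O)[C@@H](OCc2ccc3ccccc3c2)[C@@H](C#C[Si](C)(C)C)[C@@H]1O | intermediate
10 | methyl 3,6,7-trideoxy-4-O-(naphthalen-2-ylmethyl)-3-C-[(trimethylsilyl)ethynyl]-α-D-altro-hept-6-ynopyranoside | CO[C@H]1O[C@H](C#C)[C@@H](OCc2ccc3ccccc3c2)[C@@H](C#C[Si](C)(C)C)[C@@H]1O | intermediate (not isolated)
11 | methyl 3,6,7-trideoxy-3-C-ethynyl-4-O-(naphthalen-2-ylmethyl)-α-D-altro-hept-6-ynopyranoside | CO[C@H]1O[C@H](C#C)[C@@H](OCc2ccc3ccccc3c2)[C@@H](C#C)[C@@H]1O | intermediate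
12 | 3,6,7-trideoxy-3-C-ethynyl-4-O-(naphthalen-2-ylmethyl)-D-altro-hept-6-ynopyranose (anomeric mixture) | OC1O[C@H](C#C)[C@@H](OCc2ccc3ccccc3c2)[C@@H](C#C)[C@@H]1O | intermediate
13 | (3R,4S,5S,6R)-4-ethynyl-5-(naphthalen-2-ylmethoxy)oct-1-en-7-yne-3,6-diol | C=C[C@@H](O)[C@H](C#C)[C@H](OCc1ccc2ccccc2c1)[C@H](O)C#C | intermediate
14 | (4S,5R)-5-ethenyl-4-[(1S,2R)-2-hydroxy-1-(naphthalen-2-ylmethoxy)but-3-yn-1-yl]-3-methylideneoxolan-2-one | C=C1C(=O)O[C@H](C=C)[C@H]1[C@H](OCc2ccc3ccccc3c2)[C@H](O)C#C | intermediate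
15 | methyl (3R,4S)-4-[(2R,3S)-2-ethenyl-4-methylidene-5-oxooxolan-3-yl]-3-hydroxy-2-methylidene-4-(naphthalen-2-ylmethoxy)butanoate | C=C1C(=O)O[C@H](C=C)[C@H]1[C@H](OCc2ccc3ccccc3c2)[C@H](O)C(=C)C(=O)OC | intermediate
16 | acrolein | C=CC=O | starting material
17 | allyl chloride | C=CCCl | starting material
18 | (3R,4R)-4-chlorohexa-1,5-dien-3-ol | C=C[C@@H](O)[C@H](Cl)C=C | intermediate
19 | chloro{[(3R,4R)-4-chlorohexa-1,5-dien-3-yl]oxy}di(propan-2-yl)silane | C=C[C@@H](O[Si](Cl)(C(C)C)C(C)C)[C@H](Cl)C=C | intermediate (not isolated)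
20 | mixed diisopropylsilylene acetal joining O9 of 15 and the oxygen of 18 | C=C1C(=O)O[C@H](C=C)[C@H]1[C@H](OCc2ccc3ccccc3c2)[C@H](O[Si](C(C)C)(C(C)C)O[C@H](C=C)[C@H](Cl)C=C)C(=C)C(=O)OC | intermediate
21 | seven-membered silaketal (ring Si–O9–C9–C10=C1–C2–O2), CO2Me on C10, (R)-1-chloroprop-2-enyl on C2 | C=C1C(=O)O[C@H](C=C)[C@H]1[C@H](OCc2ccc3ccccc3c2)[C@@H]2O[Si](C(C)C)(C(C)C)O[C@@H]([C@H](Cl)C=C)C=C2C(=O)OC | intermediate
22 | 9-hydroxy (E)-enoate with (2R,3S)-3-ethenyloxiran-2-yl on C1 and naphthylmethyl ether on O8 | C=C1C(=O)O[C@H](C=C)[C@H]1[C@H](OCc2ccc3ccccc3c2)[C@H](O)/C(C(=O)OC)=C\[C@H]2O[C@H]2C=C | intermediate (not isolated)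
23 | 9-O-acetate of 22 | C=C1C(=O)O[C@H](C=C)[C@H]1[C@H](OCc2ccc3ccccc3c2)[C@H](OC(C)=O)/C(C(=O)OC)=C\[C@H]2O[C@H]2C=C | intermediate
24 | 9-O-acetyl 8-hydroxy epoxy enoate | C=C1C(=O)O[C@H](C=C)[C@H]1[C@H](O)[C@H](OC(C)=O)/C(C(=O)OC)=C\[C@H]2O[C@H]2C=C | intermediate
25 | angelic acid | C/C=C(/C)C(=O)O | starting material
26 | (Z)-2-methylbut-2-en-1-ol | C/C=C(/C)CO | intermediate
27 | [(2R,3S)-2,3-dimethyloxiran-2-yl]methanol | OC[C@@]1(C)O[C@H]1C | intermediate
28 | (2S,3S)-2,3-dimethyloxirane-2-carboxylic acid | OC(=O)[C@@]1(C)O[C@H]1C | intermediate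
29 | (2S,3S)-2,3-dimethyloxirane-2-carboxylic 2,4,6-trichlorobenzoic anhydride | O=C(OC(=O)[C@@]1(C)O[C@H]1C)c1c(Cl)cc(Cl)cc1Cl | intermediate (not isolated)
30 | 8-O-[(2S,3S)-2,3-dimethyloxirane-2-carbonyl] 9-O-acetyl open-chain diene | C=C1C(=O)O[C@H](C=C)[C@H]1[C@H](OC(=O)[C@@]2(C)O[C@H]2C)[C@H](OC(C)=O)/C(C(=O)OC)=C\[C@H]2O[C@H]2C=C | intermediate
31 | CNP0077533.1 | C=C1C(=O)O[C@@H]2/C=C\[C@@H]3O[C@@H]3/C=C(/C(=O)OC)[C@@H](OC(C)=O)[C@@H](OC(=O)[C@@]3(C)O[C@H]3C)[C@@H]12 | target

**Step count.** Total: 20 steps. Longest linear sequence: 16 steps (1–10, 12–15, 19, 20).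

**Steps most likely to fail**

1. Step 20 (macrocyclic metathesis). The strained ten-membered ring may close slowly, so that oligomerisation, an E/Z mixture at C4=C5 or capture of the carbene by the methylene lactone takes over. Fallback: set out from 21 and close the ten-membered ring there, by a second ring-closing metathesis of the C4 and C5 vinyl groups. At that stage the seven-membered silaketal still holds C9 and C2 together and C2–C3 is a flexible chlorohydrin, not an epoxide. This gives the macrocyclic silaketal chloride F1. Bu4NF then cleaves the tether and closes the epoxide inside the ring to the macrocyclic 9-hydroxy epoxide F2. Ac2O gives its 9-acetate F3, DDQ frees the 8-hydroxyl to give F4, and Yamaguchi esterification with 28 returns to the route at 31.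

2. Step 13 (silicon-tethered metathesis). Five olefins are present, so crossed pairings may form (the C4 vinyl closing an eight-membered ring, or macrocycles through the C5 vinyl), and the hindered electron-poor acrylate may react sluggishly. Fallback: set out from 15 and tether it to plain allyl alcohol (iPr2SiCl2, imidazole) to give the allyl silaketal F5, in which only one olefin can reach the acrylate. Ring-closing metathesis gives the seven-membered silaketal F6 and HF·pyridine the (E)-enoate diol F7. TEMPO/PhI(OAc)2 oxidises only the primary allylic alcohol to the hydroxy enal F8 (in equilibrium with its lactol). γ-Chloroallylboration with the reagent of step 11 then builds C3 and C4 on the main chain and gives the chlorohydrin diol F9. DBU closes the epoxide to 22, and acetylation returns to the route at 23.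

3. Step 9 (cyclocarbonylation). Site selectivity may be poor: the C9 hydroxyl could close a six-membered ring, the second alkyne could react, or the diyne could oligomerise. Fallback: set out from 11, whose only hydroxyl is O2, and run the same PdCl2/SnCl2/PPh3/CO cyclocarbonylation on the pyranoside. The ring must flip to the 1C4 chair, which places O2 and the 3-ethynyl group diequatorial; this gives the trans-fused lactone pyranoside F10. Aqueous acid gives the lactol F11, and Takai–Lombardo methylenation (Zn, CH2Br2, TiCl4), which spares the lactone and its exocyclic olefin, returns to the route at 14.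

**Further compounds**

F1 | step 20 | macrocyclic silaketal chloride (ten-membered ring closed, O9 and O2 bridged by Si(iPr)2, chloride at C3) | C=C1C(=O)O[C@@H]2/C=C\[C@@H](Cl)[C@@H]3O[Si](C(C)C)(C(C)C)O[C@H](C(C(=O)OC)=C3)[C@@H](OCc4ccc5ccccc5c4)[C@@H]12
F2 | step 20 | macrocyclic 9-hydroxy 2,3-epoxide with O8 naphthylmethyl ether | C=C1C(=O)O[C@@H]2/C=C\[C@@H]3O[C@@H]3/C=C(/C(=O)OC)[C@@H](O)[C@@H](OCc4ccc5ccccc5c4)[C@@H]12
F3 | step 20 | macrocyclic 9-acetate with O8 naphthylmethyl ether | C=C1C(=O)O[C@@H]2/C=C\[C@@H]3O[C@@H]3/C=C(/C(=O)OC)[C@@H](OC(C)=O)[C@@H](OCc4ccc5ccccc5c4)[C@@H]12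
F4 | step 20 | macrocyclic 9-acetate 8-alcohol | C=C1C(=O)O[C@@H]2/C=C\[C@@H]3O[C@@H]3/C=C(/C(=O)OC)[C@@H](OC(C)=O)[C@@H](O)[C@@H]12
F5 | step 13 | allyl diisopropylsilyl mixed acetal of 15 | C=C1C(=O)O[C@H](C=C)[C@H]1[C@H](OCc2ccc3ccccc3c2)[C@H](O[Si](C(C)C)(C(C)C)OCC=C)C(=C)C(=O)OC
F6 | step 13 | seven-membered silaketal with unsubstituted C2 | C=C1C(=O)O[C@H](C=C)[C@H]1[C@H](OCc2ccc3ccccc3c2)[C@@H]2O[Si](C(C)C)(C(C)C)OCC=C2C(=O)OC
F7 | step 13 | (E)-enoate 2,9-diol | C=C1C(=O)O[C@H](C=C)[C@H]1[C@H](OCc2ccc3ccccc3c2)[C@H](O)/C(C(=O)OC)=C\CO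
F8 | step 13 | 9-hydroxy enal (open form of the lactol) | C=C1C(=O)O[C@H](C=C)[C@H]1[C@H](OCc2ccc3ccccc3c2)[C@H](O)/C(C(=O)OC)=C\C=O
F9 | step 13 | chlorohydrin diol | C=C1C(=O)O[C@H](C=C)[C@H]1[C@H](OCc2ccc3ccccc3c2)[C@H](O)/C(C(=O)OC)=C\[C@@H](O)[C@H](Cl)C=C
F10 | step 9 | methyl glycoside with trans-fused 2,3-α-methylene lactone | CO[C@H]1O[C@H](C#C)[C@@H](OCc2ccc3ccccc3c2)[C@H]2C(=C)C(=O)O[C@H]12
F11 | step 9 | corresponding lactol | OC1O[C@H](C#C)[C@@H](OCc2ccc3ccccc3c2)[C@H]2C(=C)C(=O)O[C@H]12
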